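The cyclohexanone ring is symmetric about the C1–C4 axis. The tertiary carbinol C1 and the ketone C4 are 1,4-related, so C1–C2 and C1–C6 can both be cut, leaving C1 as an ester carbon and C2/C6 as nucleophilic carbons β to C4. In one operation a 3-oxopentane-1,5-diyl bis-Grignard reagent, with C4 masked as a 5,5-dimethyl-1,3-dioxane ketal, adds twice to methyl 3-(tert-butyldimethylsilyloxy)propanoate. This closes the six-membered ring and installs the C1 hydroxyl and the two-carbon side chain together. Acid unmasking and acylation of the primary hydroxyl with palmitoyl chloride complete the target.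

Key step: step 4

Remark on the chemistry: the target is achiral (C1 carries two identical ring arms), so no configuration has to be set; C4 is carried as a 5,5-dimethyl-1,3-dioxane rather than a 1,3-dioxolane because γ-alkoxy organomagnesium reagents of the dioxolane type are prone to close to alkoxycyclopropanes near room temperature, and the chlorides are kept because they are poor partners for Wurtz coupling yet insert highly reactive magnesium below 20 °C.

Step 1
Reactants: 1 1,5-dichloropentan-3-one; 2 2,2-dimethylpropane-1,3-diol (neopentyl glycol)
Product: 3 2,2-bis(2-chloroethyl)-5,5-dimethyl-1,3-dioxane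
Conditions: HC(OEt)3, p-TsOH·H2O (cat.), CH2Cl2, rt
Reagents that add atoms: none
Why: Acid-catalysed ketalisation, with the orthoester taking up the water, should form the six-membered ketal at room temperature, so the β-chloro ketone is never heated and loss of HCl to vinyl ketones is avoided.

Step 2
Reactants: 3 2,2-bis(2-chloroethyl)-5,5-dimethyl-1,3-dioxane
Product: 4 2,2-bis[2-(chloromagnesio)ethyl]-5,5-dimethyl-1,3-dioxane (used as a titrated THF solution, cannulated off the excess metal)
Conditions: Mg* (commercial slurry of highly reactive magnesium powder, 3 equiv), THF, 0 → 20 °C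
Reagents that add atoms: magnesium, [Mg]
Why: Grignard formation by insertion of magnesium into both primary C–Cl bonds (a di-Grignard reagent from a 1,5-dihalide) should run at or below 20 °C with the highly reactive metal, the C–Cl bond being a poor electrophile for intramolecular Wurtz coupling to a cyclopentane and the gem-dimethyl dioxane holding back 1,3-elimination of the γ-alkoxy C–Mg bond.

Step 3
Reactants: 5 methyl 3-hydroxypropanoate
Product: 6 methyl 3-(tert-butyldimethylsilyloxy)propanoate
Conditions: TBSCl, imidazole, CH2Cl2, 0 °C → rt
Reagents that add atoms: tert-butyldimethylsilyl chloride, CC(C)(C)[Si](C)(C)Cl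
Why: Silylation of an unhindered primary alcohol with a silyl chloride and imidazole is a standard protection that leaves the methyl ester untouched and gives an ether inert to organomagnesium reagents.

Step 4
Reactants: 4 2,2-bis[2-(chloromagnesio)ethyl]-5,5-dimethyl-1,3-dioxane; 6 methyl 3-(tert-butyldimethylsilyloxy)propanoate
Product: 9 9-[2-(tert-butyldimethylsilyloxy)ethyl]-3,3-dimethyl-1,5-dioxaspiro[5.5]undecan-9-ol, via keto Grignard 7 (not isolated), via chloromagnesium alkoxide 8 (not isolated)
Conditions: 6 added over 2 h to 4 (1.3 equiv), THF, 0 °C → rt; sat. aq NH4Cl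
Reagents that add atoms: none
Why: One C–Mg end of 4 adds to the ester carbonyl of 6 and methoxide is expelled (acyl substitution) to give keto Grignard 7, whose remaining C–Mg bond attacks the new ketone intramolecularly to give alkoxide 8, protonated on work-up to 9. The closest known reaction type is the annulation of esters with pentane-1,5-diyl di-Grignard reagents to 1-substituted cyclohexanols, combined with the established use of β-ketal Grignard reagents as homoenolate equivalents. The ring closes in a 6-exo-trig mode and so completes C1–C2 and C1–C6 of the cyclohexane. No stereocentre is created, because C1 carries two identical ring arms and the product has a mirror plane. The step needs cyclisation of 7 to outrun intermolecular attack by a second reagent molecule, enolisation, and E1cB loss of silanolate from the β-silyloxy ketone; the five-atom tether (high effective molarity of the second C–Mg bond) and slow addition of 6 into an excess of 4 at moderate dilution should secure this, while the ketal and the silyl ether are inert to the reagent.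

Step 5
Reactants: 9 9-[2-(tert-butyldimethylsilyloxy)ethyl]-3,3-dimethyl-1,5-dioxaspiro[5.5]undecan-9-ol
Product: 10 4-hydroxy-4-(2-hydroxyethyl)cyclohexan-1-one
Conditions: 1 M aq HCl, THF, rt; solid NaHCO3, concentrate
Reagents that add atoms: water, O
Why: Acid-catalysed hydrolysis should cleave the primary silyl ether and the ketone ketal in one pot, and the tertiary carbinol, being γ to the carbonyl, has neither a retro-aldol nor a β-elimination pathway and should not ionise in dilute acid at room temperature.

Step 6
Reactants: 10 4-hydroxy-4-(2-hydroxyethyl)cyclohexan-1-one; 11 palmitoyl chloride (hexadecanoyl chloride)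
Product: 12 2-(1-hydroxy-4-oxocyclohexyl)ethyl hexadecanoate (CNP0237183.0)
Conditions: 11 (1.05 equiv), 2,4,6-collidine, CH2Cl2, 0 °C
Reagents that add atoms: none
Why: Chemoselective O-acylation with an acid chloride and a weak hindered pyridine base should esterify only the unhindered primary hydroxyl, since the tertiary carbinol is inert without a nucleophilic catalyst and the base is too weak to form a ketene or an enol ester.

Compound list
1 | 1,5-dichloropentan-3-one | ClCCC(=O)CCCl | starting material
2 | 2,2-dimethylpropane-1,3-diol (neopentyl glycol) | OCC(C)(C)CO | starting material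
3 | 2,2-bis(2-chloroethyl)-5,5-dimethyl-1,3-dioxane | ClCCC1(CCCl)OCC(C)(C)CO1 | intermediate
4 | 2,2-bis[2-(chloromagnesio)ethyl]-5,5-dimethyl-1,3-dioxane (bis-Grignard reagent, THF solution) | Cl[Mg]CCC1(CC[Mg]Cl)OCC(C)(C)CO1 | intermediate
5 | methyl 3-hydroxypropanoate | COC(=O)CCO | starting material
6 | methyl 3-(tert-butyldimethylsilyloxy)propanoate | COC(=O)CCO[Si](C)(C)C(C)(C)C | intermediate
7 | keto Grignard: chloromagnesium derivative of 2-[5-(tert-butyldimethylsilyloxy)-3-oxopentyl]-2-ethyl-5,5-dimethyl-1,3-dioxane, metalated at the ethyl terminus (not isolated) | CC(C)(C)[Si](C)(C)OCCC(=O)CCC1(CC[Mg]Cl)OCC(C)(C)CO1 | intermediate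
8 | chloromagnesium alkoxide of 9 (not isolated) | CC(C)(C)[Si](C)(C)OCCC1(O[Mg]Cl)CCC2(CC1)OCC(C)(C)CO2 | intermediate
9 | 9-[2-(tert-butyldimethylsilyloxy)ethyl]-3,3-dimethyl-1,5-dioxaspiro[5.5]undecan-9-ol (achiral) | CC(C)(C)[Si](C)(C)OCCC1(O)CCC2(CC1)OCC(C)(C)CO2 | intermediate
10 | 4-hydroxy-4-(2-hydroxyethyl)cyclohexan-1-one (achiral) | OCCC1(O)CCC(=O)CC1 | intermediate
11 | palmitoyl chloride (hexadecanoyl chloride) | CCCCCCCCCCCCCCCC(=O)Cl | starting material
12 | 2-(1-hydroxy-4-oxocyclohexyl)ethyl hexadecanoate (achiral) | CCCCCCCCCCCCCCCC(=O)OCCC1(O)CCC(=O)CC1 | target

Total step count: 6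
Longest linear sequence: 5 steps (steps 1, 2, 4, 5, 6, from 1,5-dichloropentan-3-one); step 3 is a one-step side branch.

Steps most likely to fail

Step 4 (ring-forming double addition). The intermediate ketone may be attacked by a second reagent molecule and oligomerise. It may also be deprotonated and lose silanolate, or be reduced by β-hydride transfer before the ring closes. The fallback takes the six-membered ring ready-made instead of closing it. It sets out from diol 2, which would be condensed with one carbonyl of commercial cyclohexane-1,4-dione (p-TsOH cat., toluene, azeotropic water removal) to give 3,3-dimethyl-1,5-dioxaspiro[5.5]undecan-9-one F1. Aldol-type addition of the lithium enolate of ethyl acetate (LiN(iPr)2, EtOAc, THF, −78 °C) to the free ketone should give ethyl 2-(9-hydroxy-3,3-dimethyl-1,5-dioxaspiro[5.5]undecan-9-yl)acetate F2. Reduction of the ester with LiAlH4 in THF at 0 °C should give 9-(2-hydroxyethyl)-3,3-dimethyl-1,5-dioxaspiro[5.5]undecan-9-ol F3. Hydrolysis of the ketal with 1 M aqueous HCl in THF then comes back to the route at keto diol 10, bypassing 9.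

Step 2 (double magnesium insertion). Insertion may stop after one C–Cl bond, the first C–Mg end may couple with the remaining C–Cl bond to close a cyclopentane, or a slow insertion may allow 1,3-elimination across the ketal carbon. The fallback metalates by electron transfer at low temperature instead of by direct insertion. It sets out from dichloride 3, which on reductive lithiation with lithium powder and catalytic 4,4′-di-tert-butylbiphenyl in THF at −78 °C should give 2,2-bis(2-lithioethyl)-5,5-dimethyl-1,3-dioxane F4. Transmetalation with anhydrous MgCl2 (2 equiv, THF, −78 → 0 °C) then comes back to the route at bis-Grignard reagent 4.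

Step 5 (one-pot unmasking). The tertiary carbinol may ionise and lose water while the hindered dioxane ketal is still being hydrolysed, and the small water-soluble keto diol may be lost during aqueous work-up. The fallback removes the two masks one at a time without mineral acid. It sets out from 9, which on ketal cleavage with pyridinium p-toluenesulfonate in wet acetone at reflux should give 4-hydroxy-4-[2-(tert-butyldimethylsilyloxy)ethyl]cyclohexan-1-one F5, a lipophilic compound that can be extracted and purified normally. Tetrabutylammonium fluoride in THF, with a non-aqueous work-up (CaCO3 and sulfonic acid resin, filtration, evaporation), should then free the primary hydroxyl and come back to the route at 10. Any early loss of the silyl group in the first stage leads to 10 as well.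

Further compounds
F1 | step 4 | 3,3-dimethyl-1,5-dioxaspiro[5.5]undecan-9-one | O=C1CCC2(CC1)OCC(C)(C)CO2
F2 | step 4 | ethyl 2-(9-hydroxy-3,3-dimethyl-1,5-dioxaspiro[5.5]undecan-9-yl)acetate | CCOC(=O)CC1(O)CCC2(CC1)OCC(C)(C)CO2
F3 | step 4 | 9-(2-hydroxyethyl)-3,3-dimethyl-1,5-dioxaspiro[5.5]undecan-9-ol | OCCC1(O)CCC2(CC1)OCC(C)(C)CO2
F4 | step 2 | 2,2-bis(2-lithioethyl)-5,5-dimethyl-1,3-dioxane | [Li]CCC1(CC[Li])OCC(C)(C)CO1
F5 | step 5 | 4-hydroxy-4-[2-(tert-butyldimethylsilyloxy)ethyl]cyclohexan-1-one | CC(C)(C)[Si](C)(C)OCCC1(O)CCC(=O)CC1
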